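## Retrosynthetic overview

1. Target 16 ⇐ oxolane 14 by a one-flask, bromide-terminated ring expansion (oxolane → 3-bromo-oxane, C–Br set by inversion) that also converts the tertiary ring alcohol into the bromide (key step, last).
2. 14 ⇐ 13 (chlorohydrin of the ring alkene) ⇐ Z-homoallylic alcohol 11 (hydroxyl-directed epoxidation, then 5-endo cyclisation closes the oxolane).
3. 11 ⇐ alkyne 9 (syn-carbomagnesiation brings the C-methyl and the Z geometry) ⇐ alkyne 4 + epoxide 7.
4. 4 ⇐ aldehyde 3 ⇐ isoprene + acrolein; 7 ⇐ methyl (R)-glycidate.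
5. Ring order: cyclohexene (step 1), oxolane (step 6), oxane by ring expansion (step 8).

Assumption: the organometallic steps are quenched with water, and the catalysts, bases, oxidants and halide sources named are bought as reagents.

## Route

Step 1
Reactants: 1 isoprene (2-methylbuta-1,3-diene); 2 acrolein (prop-2-enal)
Product: 3 (1R)-4-methylcyclohex-3-ene-1-carbaldehyde
Conditions: first-generation imidazolidinone catalyst (5S)-5-benzyl-2,2,3-trimethylimidazolidin-4-one·HCl (5 mol %), MeOH/H2O (95:5), 23 °C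
Reagents that add atoms: none
Why: Iminium-catalysed Diels–Alder reaction in which the benzyl arm shields one face of the acrolein iminium ion, giving the "para" adduct with the ring stereocentre R (about 89% ee; the minor hand becomes a diastereomer once joined to enantiopure 7 and is removed at 13).

Step 2
Reactants: 3 (1R)-4-methylcyclohex-3-ene-1-carbaldehyde
Product: 4 (4R)-4-ethynyl-1-methylcyclohex-1-ene
Conditions: TMSCHN2, n-BuLi, THF, −78 °C; add 3, −78 → 0 °C; H2O
Reagents that add atoms: trimethylsilyldiazomethane C[Si](C)(C)C=[N+]=[N-]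
Why: Colvin rearrangement (addition of lithiated TMS-diazomethane, Peterson elimination, loss of N2, 1,2-H shift of the alkylidene carbene) gives the alkyne under non-enolising conditions, so the ring stereocentre is kept.

Step 3
Reactants: 5 methyl (2R)-oxirane-2-carboxylate (methyl (R)-glycidate)
Product: 7 (2R)-2-(2-methoxypropan-2-yl)oxirane, via lithium alkoxide 6 (not isolated)
Conditions: MeLi (2.1 equiv), Et2O, −78 °C; then MeOTf (2.2 equiv), −78 → 0 °C
Reagents that add atoms: methyllithium [Li]C; methyl trifluoromethanesulfonate COS(=O)(=O)C(F)(F)F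
Why: Double addition of MeLi to the ester (faster than epoxide opening at −78 °C) and O-methylation of the tertiary alkoxide in the same flask; the stereocentre comes unchanged from the glycidate and the methyl ether masks the tertiary oxygen until step 8.

Step 4
Reactants: 4 (4R)-4-ethynyl-1-methylcyclohex-1-ene; 7 (2R)-2-(2-methoxypropan-2-yl)oxirane
Product: 9 (3R)-2-methoxy-2-methyl-6-[(1R)-4-methylcyclohex-3-en-1-yl]hex-5-yn-3-ol, via lithium acetylide 8 (not isolated)
Conditions: n-BuLi, THF, −78 °C; then 7, DMPU, −78 → 23 °C; H2O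
Reagents that add atoms: none
Why: SN2 opening of the terminal epoxide at its CH2 by the lithium acetylide (epoxide alkynylation); neither stereocentre is touched.

Step 5
Reactants: 9 (3R)-2-methoxy-2-methyl-6-[(1R)-4-methylcyclohex-3-en-1-yl]hex-5-yn-3-ol
Product: 11 (3R,5Z)-2-methoxy-2-methyl-6-[(1R)-4-methylcyclohex-3-en-1-yl]hept-5-en-3-ol, via alkenylmagnesium species 10 (not isolated)
Conditions: MeMgBr (5 equiv), Fe(acac)3 (15 mol %), dppe (15 mol %), THF, −78 → 0 °C; H2O
Reagents that add atoms: methylmagnesium bromide C[Mg]Br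
Why: Alkoxide-directed iron-catalysed syn-carbomagnesiation of a homopropargylic alcohol puts methyl on the distal alkyne carbon and magnesium on the proximal one (five-membered chelate), so protonation gives the Z alkene with the cyclohexenyl group cis to the chain.

Step 6
Reactants: 11 (3R,5Z)-2-methoxy-2-methyl-6-[(1R)-4-methylcyclohex-3-en-1-yl]hept-5-en-3-ol
Product: 13 (2S,3S,5R)-5-(2-methoxypropan-2-yl)-2-methyl-2-[(1R)-4-methylcyclohex-3-en-1-yl]oxolan-3-ol, via epoxy alcohol 12 (not isolated)
Conditions: VO(acac)2 (5 mol %), t-BuOOH (1.3 equiv), CH2Cl2, 0 → 23 °C; then CSA (10 mol %), 23 °C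
Reagents that add atoms: tert-butyl hydroperoxide CC(C)(C)OO
Why: Hydroxyl-directed vanadium-catalysed epoxidation (chair vanadate transition state, CMe2OMe equatorial, allylic strain from the Z substituent) gives the 1,3-syn epoxy alcohol and leaves the remote ring alkene alone, then acid-catalysed 5-endo epoxide opening at the tertiary carbon with inversion closes the oxolane and fixes C-2 and C-3.

Step 7
Reactants: 13 (2S,3S,5R)-5-(2-methoxypropan-2-yl)-2-methyl-2-[(1R)-4-methylcyclohex-3-en-1-yl]oxolan-3-ol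
Product: 14 (2S,3S,5R)-2-[(1R,3S,4S)-3-chloro-4-hydroxy-4-methylcyclohexyl]-5-(2-methoxypropan-2-yl)-2-methyloxolan-3-ol
Conditions: NCS (1.1 equiv), acetone/H2O (4:1), 0 → 23 °C
Reagents that add atoms: N-chlorosuccinimide O=C1CCC(=O)N1Cl; water O
Why: Chlorohydrin formation on the only remaining alkene, where Cl+ adds axially to the secondary carbon on the face anti to the side chain and water opens the chloronium ion at the tertiary carbon from the other face (Markovnikov and Fürst–Plattner trans-diaxial).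

Step 8
Reactants: 14 (2S,3S,5R)-2-[(1R,3S,4S)-3-chloro-4-hydroxy-4-methylcyclohexyl]-5-(2-methoxypropan-2-yl)-2-methyloxolan-3-ol
Product: 16 (2S,3S,5S)-5-bromo-2-[(1R,3S,4S)-4-bromo-3-chloro-4-methylcyclohexyl]-2,6,6-trimethyloxan-3-ol, via exo-bromide 15 (not isolated)
Conditions: HBr (anhydrous, 4 equiv, in CH2Cl2), ZnBr2 (20 mol %), CH2Cl2, −40 → 0 °C; cold aq. NaHCO3
Reagents that add atoms: hydrogen bromide Br
Why: Proposed new method: a bromide-terminated oxolane-to-oxane ring expansion under reversible-ionisation control, in which HBr/ZnBr2 ionises the tertiary C–OMe bond with help from the ring oxygen to a bicyclic oxiranium ion, bromide capture at the tertiary carbon gives exo-bromide 15 that re-ionises easily (eliminated alkene is recycled by HBr), while SN2 capture at the secondary ring carbon anti to oxygen (inversion, R to S) gives the kinetically robust equatorial secondary bromide of the oxane, so material funnels to the six-membered ring, and in the same flask the tertiary ring alcohol becomes the bromide with retention because its β-chloro cation (chloronium) is captured axially anti to chlorine; the closest known reactions are the zinc-acetate-mediated ring expansion of oxolanyl carbinol sulfonates through bicyclic oxonium ions with carboxylate nucleophiles, its reverse (ring contraction on attempted displacement at C-3 of 2,2-dimethyloxan-3-yl sulfonates), and hydrobromination of tertiary alcohols.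

## Compound list

1 | isoprene (2-methylbuta-1,3-diene) | C=CC(C)=C | starting material
2 | acrolein (prop-2-enal) | C=CC=O | starting material
3 | (1R)-4-methylcyclohex-3-ene-1-carbaldehyde | O=C[C@@H]1CCC(C)=CC1 | intermediate
4 | (4R)-4-ethynyl-1-methylcyclohex-1-ene | C#C[C@@H]1CCC(C)=CC1 | intermediate
5 | methyl (2R)-oxirane-2-carboxylate | COC(=O)[C@H]1CO1 | starting material
6 | lithium 2-[(2R)-oxiran-2-yl]propan-2-olate (not isolated) | [Li+].CC(C)([O-])[C@H]1CO1 | intermediate
7 | (2R)-2-(2-methoxypropan-2-yl)oxirane | COC(C)(C)[C@H]1CO1 | intermediate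
8 | lithium acetylide of 4, {[(1R)-4-methylcyclohex-3-en-1-yl]ethynyl}lithium (not isolated) | [Li]C#C[C@@H]1CCC(C)=CC1 | intermediate
9 | (3R)-2-methoxy-2-methyl-6-[(1R)-4-methylcyclohex-3-en-1-yl]hex-5-yn-3-ol | COC(C)(C)[C@H](O)CC#C[C@@H]1CCC(C)=CC1 | intermediate
10 | syn-carbomagnesiation adduct of 9: C-5 alkenylmagnesium bromide and O-3 bromomagnesium alkoxide of 11, methyl cis to magnesium (not isolated) | COC(C)(C)[C@H](O[Mg]Br)C/C([Mg]Br)=C(C)\[C@@H]1CCC(C)=CC1 | intermediate
11 | (3R,5Z)-2-methoxy-2-methyl-6-[(1R)-4-methylcyclohex-3-en-1-yl]hept-5-en-3-ol | COC(C)(C)[C@H](O)C/C=C(C)\[C@@H]1CCC(C)=CC1 | intermediate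
12 | (2R)-3-methoxy-3-methyl-1-{(2S,3R)-3-methyl-3-[(1R)-4-methylcyclohex-3-en-1-yl]oxiran-2-yl}butan-2-ol (not isolated) | COC(C)(C)[C@H](O)C[C@@H]1O[C@]1(C)[C@@H]2CCC(C)=CC2 | intermediate
13 | (2S,3S,5R)-5-(2-methoxypropan-2-yl)-2-methyl-2-[(1R)-4-methylcyclohex-3-en-1-yl]oxolan-3-ol | COC(C)(C)[C@H]1C[C@H](O)[C@](C)([C@@H]2CCC(C)=CC2)O1 | intermediate
14 | (2S,3S,5R)-2-[(1R,3S,4S)-3-chloro-4-hydroxy-4-methylcyclohexyl]-5-(2-methoxypropan-2-yl)-2-methyloxolan-3-ol | COC(C)(C)[C@H]1C[C@H](O)[C@](C)([C@@H]2CC[C@](C)(O)[C@@H](Cl)C2)O1 | intermediate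
15 | (2S,3S,5R)-2-[(1R,3S,4S)-4-bromo-3-chloro-4-methylcyclohexyl]-5-(2-bromopropan-2-yl)-2-methyloxolan-3-ol (not isolated) | CC(C)(Br)[C@H]1C[C@H](O)[C@](C)([C@@H]2CC[C@](C)(Br)[C@@H](Cl)C2)O1 | intermediate
16 | (2S,3S,5S)-5-bromo-2-[(1R,3S,4S)-4-bromo-3-chloro-4-methylcyclohexyl]-2,6,6-trimethyloxan-3-ol | CC1(C)O[C@@](C)([C@@H]2CC[C@](C)(Br)[C@@H](Cl)C2)[C@@H](O)C[C@@H]1Br | target

## Step count and risks

Total steps: 8. Longest linear sequence: 7 (steps 1, 2, 4, 5, 6, 7, 8; step 3 makes the side fragment).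

Most likely to fail:

**Step 8 (proposed ring expansion and tertiary bromination).** The exo-bromide 15 may not funnel to the oxane, or the acid may erode the ethers or exchange the ring chloride. The fallback uses known chemistry only and sets out from 13. TMSBr with 2,6-di-tert-butylpyridine (CH2Cl2, −40 °C, no free HBr, so the ring alkene survives) exchanges the tertiary methyl ether for bromide and silylates the ring hydroxyl, giving the exo-bromide silyl ether (2S,3S,5R)-5-(2-bromopropan-2-yl)-2-methyl-2-[(1R)-4-methylcyclohex-3-en-1-yl]-3-(trimethylsilyloxy)oxolane F5. Zinc dust (THF/EtOH, 23 °C) then effects a Boord-type reductive β-elimination that opens the oxolane to the hydroxy-alkene (2S,3S)-6-methyl-2-[(1R)-4-methylcyclohex-3-en-1-yl]-3-(trimethylsilyloxy)hept-5-en-2-ol F6. TBCO (2,4,4,6-tetrabromocyclohexa-2,5-dienone) in MeNO2 carries out the known 6-endo bromoetherification of the side-chain alkene through a chair transition state (bromine and cyclohexenyl equatorial; only this alkene has an internal nucleophile). This gives the bromo-oxane (2S,3S,5S)-5-bromo-2,6,6-trimethyl-2-[(1R)-4-methylcyclohex-3-en-1-yl]-3-(trimethylsilyloxy)oxane F7, which is separated from minor isomers. NCS in aqueous acetone gives the trans-diaxial chlorohydrin with loss of the silyl ether, (2S,3S,5S)-5-bromo-2-[(1R,3S,4S)-3-chloro-4-hydroxy-4-methylcyclohexyl]-2,6,6-trimethyloxan-3-ol F8. HBr in CH2Cl2 at −40 °C converts the tertiary alcohol into the bromide and the route is rejoined at 16.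

**Step 5 (directed carbomagnesiation).** The α-branched alkyne carbon may react slowly or with poor regiocontrol. The fallback sets out from 9. Ph3PAuCl/AgOTf (2 mol % each, CH2Cl2) brings about 5-endo-dig cycloisomerisation to the enol ether (2R)-2-(2-methoxypropan-2-yl)-5-[(1R)-4-methylcyclohex-3-en-1-yl]-2,3-dihydrofuran F1. DMDO (acetone, −78 °C) epoxidises the electron-rich enol ether anti to the C-2 substituent, much faster than the ring alkene, giving the anhydro epoxide 3-(2-methoxypropan-2-yl)-1-[(1R)-4-methylcyclohex-3-en-1-yl]-2,6-dioxabicyclo[3.1.0]hexane (oxirane oxygen trans to the C-3 side chain) F2. MeMgBr with CuI (cat.) opens it at the acetal carbon anti to the oxirane oxygen, which puts methyl trans to the new hydroxyl and rejoins the route at 13 (11 and 12 are bypassed).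

**Step 7 (chlorohydrin).** Allylic chlorination or a poor diastereomer ratio is possible. The fallback sets out from 13. NBS in aqueous acetone gives the trans-diaxial bromohydrin (2S,3S,5R)-2-[(1R,3S,4S)-3-bromo-4-hydroxy-4-methylcyclohexyl]-5-(2-methoxypropan-2-yl)-2-methyloxolan-3-ol F3; bromonium formation is reversible, which is why this is highly selective on limonene-type rings. K2CO3 in MeOH closes it to the epoxide with oxygen cis to the side chain, (2S,3S,5R)-5-(2-methoxypropan-2-yl)-2-methyl-2-[(1S,4R,6R)-1-methyl-7-oxabicyclo[4.1.0]heptan-4-yl]oxolan-3-ol F4. LiCl/AcOH in THF opens the epoxide by SN2 at the secondary carbon (trans-diaxial) and the route is rejoined at 14.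

Further compounds

F1 | step 5 | (2R)-2-(2-methoxypropan-2-yl)-5-[(1R)-4-methylcyclohex-3-en-1-yl]-2,3-dihydrofuran | COC(C)(C)[C@H]1CC=C(O1)[C@@H]2CCC(C)=CC2
F2 | step 5 | 3-(2-methoxypropan-2-yl)-1-[(1R)-4-methylcyclohex-3-en-1-yl]-2,6-dioxabicyclo[3.1.0]hexane, oxirane oxygen trans to the C-3 side chain | COC(C)(C)[C@H]1C[C@@H]2O[C@@]2(O1)[C@@H]3CCC(C)=CC3
F3 | step 7 | (2S,3S,5R)-2-[(1R,3S,4S)-3-bromo-4-hydroxy-4-methylcyclohexyl]-5-(2-methoxypropan-2-yl)-2-methyloxolan-3-ol | COC(C)(C)[C@H]1C[C@H](O)[C@](C)([C@@H]2CC[C@](C)(O)[C@@H](Br)C2)O1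
F4 | step 7 | (2S,3S,5R)-5-(2-methoxypropan-2-yl)-2-methyl-2-[(1S,4R,6R)-1-methyl-7-oxabicyclo[4.1.0]heptan-4-yl]oxolan-3-ol | COC(C)(C)[C@H]1C[C@H](O)[C@](C)([C@@H]2CC[C@]3(C)O[C@@H]3C2)O1
F5 | step 8 | (2S,3S,5R)-5-(2-bromopropan-2-yl)-2-methyl-2-[(1R)-4-methylcyclohex-3-en-1-yl]-3-(trimethylsilyloxy)oxolane | CC(C)(Br)[C@H]1C[C@H](O[Si](C)(C)C)[C@](C)([C@@H]2CCC(C)=CC2)O1
F6 | step 8 | (2S,3S)-6-methyl-2-[(1R)-4-methylcyclohex-3-en-1-yl]-3-(trimethylsilyloxy)hept-5-en-2-ol | CC(C)=CC[C@H](O[Si](C)(C)C)[C@@](C)(O)[C@@H]1CCC(C)=CC1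
F7 | step 8 | (2S,3S,5S)-5-bromo-2,6,6-trimethyl-2-[(1R)-4-methylcyclohex-3-en-1-yl]-3-(trimethylsilyloxy)oxane | CC1(C)O[C@@](C)([C@@H]2CCC(C)=CC2)[C@@H](O[Si](C)(C)C)C[C@@H]1Br
F8 | step 8 | (2S,3S,5S)-5-bromo-2-[(1R,3S,4S)-3-chloro-4-hydroxy-4-methylcyclohexyl]-2,6,6-trimethyloxan-3-ol | CC1(C)O[C@@](C)([C@@H]2CC[C@](C)(O)[C@@H](Cl)C2)[C@@H](O)C[C@@H]1Br
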